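**Retrosynthetic overview**

1. Target numbering: ring C1 (CHOH), C2 (CMe2), C3 (CH), C4 (C=CH2), C5, C6; side chain C1′, C2′, C3′ … Enabling feature: a bond C6–C2′ would close a second six-membered ring (C6, C1, C2, C3, C1′, C2′), a 4,4-dimethylcyclohexane-1,3-dione with C1 and C2′ as carbonyl carbons. In that ring C6 is the acidic carbon between two carbonyls, C3 is an enone β-carbon, and the two sit 1,4 to each other.
2. Key disconnection (step 4): the unit C5–C4(=CH2) of 2,3-dibromopropene is laid across C6 and C3 of 4,4-dimethylcyclohex-5-ene-1,3-dione in one palladium-catalysed operation. C6–C5 forms by allylic alkylation and C4–C3 by reductive Heck closure, giving a bicyclo[2.2.2]octane-2,6-dione; a chiral ligand funnels the racemising intermediate into one enantiomer and so fixes C3.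
3. The temporary ring is unzipped at C6–C2′ by retro-Claisen cleavage, leaving the target carbocycle with a C1 ketone and a CH2CO2Me arm. Hydride delivered anti to the arm then sets C1.
4. Side chain: C2′–C3′ by sp3–sp2 Negishi coupling with an (E)-alkenyl iodide made from (2E,6E)-farnesyl bromide; syn hydrozirconation fixes the 3′E geometry.
5. Ring order: temporary dione ring (present from the start), then target carbocycle (step 4), then temporary ring opened (step 5).

Key step: step 4

Assumption: the sense of induction of the bisphosphine in step 4 cannot be derived from a model, so (R)-BINAP stands for whichever antipode gives (1R,4R)-7, to be fixed in the first runs; 4 is drawn as the diketone although it should be largely enolised.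

**Route**

Step 1
Reactants: 1 4,4-dimethylcyclohex-2-en-1-one
Product: 2 4,4-dimethylcyclohexa-2,5-dien-1-one
Conditions: DDQ, 1,4-dioxane, reflux
Reagents that add atoms: none
Why: DDQ dehydrogenation of the enone through its dienol should give the cross-conjugated dienone; the quaternary carbon blocks aromatisation and no stereocentre is formed.

Step 2
Reactants: 2 4,4-dimethylcyclohexa-2,5-dien-1-one
Product: 3 rac-5,5-dimethyl-7-oxabicyclo[4.1.0]hept-3-en-2-one
Conditions: H2O2 (30 % aq., 1.1 equiv), NaOH (cat.), MeOH, 0 °C
Reagents that add atoms: hydrogen peroxide, OO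
Why: Weitz–Scheffer nucleophilic epoxidation of one of the two equivalent enone double bonds; the epoxide is racemic and its stereocentres are erased in step 3.

Step 3
Reactants: 3 rac-5,5-dimethyl-7-oxabicyclo[4.1.0]hept-3-en-2-one
Product: 4 4,4-dimethylcyclohex-5-ene-1,3-dione
Conditions: Pd(PPh3)4 (3 mol %), dppe (3 mol %), toluene, 80 °C
Reagents that add atoms: none
Why: palladium-catalysed isomerisation of an α,β-epoxy ketone to the β-diketone (opening at the α-carbon, then β-hydride shift) should leave the second enone untouched; no stereocentre remains.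

Step 4
Reactants: 4 4,4-dimethylcyclohex-5-ene-1,3-dione; 5 2,3-dibromoprop-1-ene
Product: 7 (1R,4R)-3,3-dimethyl-8-methylidenebicyclo[2.2.2]octane-2,6-dione, via 2-(2-bromoallyl)dione 6 (not isolated)
Conditions: Pd2(dba)3 (2.5 mol %), (R)-BINAP (6 mol %), i-Pr2NEt, DMF, 0 °C to rt, 5 added slowly; then HCO2Na, 80 °C
Reagents that add atoms: none
Why: Proposed new method: zerovalent palladium ionises the allylic C–Br bond of 5 and the soft enolate of 4 attacks the 2-bromo-π-allyl complex through C2 (Tsuji–Trost; any O-allyl ether re-ionises), giving 6 as enantiomers that interconvert through the enol; the released catalyst then inserts into the vinyl C–Br bond, the alkenylpalladium adds syn to C5 of the enone, and because β-hydride elimination of the resulting palladium enolate would need a bridgehead alkene it is protonated, formate returning divalent palladium to zerovalent palladium (reductive Heck). The closest known reaction types are the Tsuji–Trost C-allylation of cyclic 1,3-diones with 2-haloallyl electrophiles and the intramolecular, also enantioselective, reductive Heck cyclisation of vinyl or aryl halides onto cyclohexenones; their union in one flask on a racemising substrate is new. The target carbocycle is closed 6-exo-trig (seen from the temporary six-membered ring the same event is 6-endo), which completes the bicyclo[2.2.2]octane. The two-carbon bridge can only lie on one face, so C1 and C4 of 7 are set together; the chiral bisphosphine on palladium chooses in the carbopalladation between the two rapidly equilibrating enantiomers of 6 (dynamic kinetic asymmetric transformation), so the whole mixture should be funnelled into (1R,4R)-7. Regiochemistry is secured by the substrate, since only C2 (between the carbonyls) is nucleophilic, only C5 is an enone β-carbon, and their 1,4-relationship lets the three-atom tether reach. The step needs C- over O-allylation, single over double allylation (4 in slight excess, slow addition of 5) and carbopalladation over O-vinylation to a furan (no strong base in the second stage).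

Step 5
Reactants: 7 (1R,4R)-3,3-dimethyl-8-methylidenebicyclo[2.2.2]octane-2,6-dione
Product: 8 methyl 2-[(1R)-2,2-dimethyl-6-methylidene-3-oxocyclohexyl]acetate
Conditions: NaOMe (0.2 equiv), MeOH, 0 °C to rt
Reagents that add atoms: methanol, CO
Why: retro-Claisen cleavage of the β-diketone, which cannot enolise at its bridgehead: methoxide should add to the C6 carbonyl (the C2 carbonyl is shielded by the quaternary carbon) and expel the enolate of the other ketone, opening the temporary ring without touching the stereocentre.

Step 6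
Reactants: 8 methyl 2-[(1R)-2,2-dimethyl-6-methylidene-3-oxocyclohexyl]acetate
Product: 9 (1S,3R)-3-(2-hydroxyethyl)-2,2-dimethyl-4-methylidenecyclohexan-1-ol
Conditions: LiAlH4, THF, −78 °C to 0 °C
Reagents that add atoms: none
Why: LiAlH4 reduces ester and ketone; the small hydride should attack the ring carbonyl axially, anti to the C3 arm (1,3-induction, as in the reduction of 4,4-dimethyl-3-oxo triterpenoids to equatorial alcohols), giving the cis-1,3 (1S) alcohol.

Step 7
Reactants: 9 (1S,3R)-3-(2-hydroxyethyl)-2,2-dimethyl-4-methylidenecyclohexan-1-ol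
Product: 10 (1S,3R)-3-(2-iodoethyl)-2,2-dimethyl-4-methylidenecyclohexan-1-ol
Conditions: I2, PPh3, imidazole, CH2Cl2, 0 °C
Reagents that add atoms: iodine, II
Why: Garegg–Samuelsson (Appel-type) iodination should take only the primary alcohol, since the secondary one is flanked by the quaternary carbon.

Step 8
Reactants: 10 (1S,3R)-3-(2-iodoethyl)-2,2-dimethyl-4-methylidenecyclohexan-1-ol
Product: 11 tert-butyl{[(1S,3R)-3-(2-iodoethyl)-2,2-dimethyl-4-methylidenecyclohexyl]oxy}dimethylsilane
Conditions: TBSOTf, 2,6-lutidine, CH2Cl2, −78 °C to 0 °C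
Reagents that add atoms: tert-butyldimethylsilyl trifluoromethanesulfonate, CC(C)(C)[Si](C)(C)OS(=O)(=O)C(F)(F)F
Why: silylation of the hindered secondary alcohol with the silyl triflate removes the acidic proton before the organozinc is made and prevents cyclic ether formation.

Step 9
Reactants: 12 (2E,6E)-1-bromo-3,7,11-trimethyldodeca-2,6,10-triene; 13 trimethyl(prop-1-yn-1-yl)silane
Product: 15 trimethyl[(5E,9E)-6,10,14-trimethylpentadeca-5,9,13-trien-1-yn-1-yl]silane, via lithiated silylpropyne 14 (not isolated)
Conditions: n-BuLi, THF, −78 °C; then 12, −78 °C to rt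
Reagents that add atoms: none
Why: propargylic lithiation of 13 and SN2 alkylation at the primary allylic carbon of 12; the silyl group suppresses allenic products and the alkene geometry is not touched.

Step 10
Reactants: 15 trimethyl[(5E,9E)-6,10,14-trimethylpentadeca-5,9,13-trien-1-yn-1-yl]silane
Product: 17 (6E,10E)-7,11,15-trimethylhexadeca-6,10,14-trien-2-yne, via lithium acetylide 16 (not isolated)
Conditions: MeLi·LiBr, THF, 0 °C to rt; then MeI, 0 °C
Reagents that add atoms: iodomethane, CI
Why: methyllithium cleaves the alkynyl–silicon bond to the lithium acetylide, which is C-methylated by iodomethane.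

Step 11
Reactants: 17 (6E,10E)-7,11,15-trimethylhexadeca-6,10,14-trien-2-yne
Product: 19 (2E,6E,10E)-2-iodo-7,11,15-trimethylhexadeca-2,6,10,14-tetraene, via alkenylzirconocene chloride 18 (not isolated)
Conditions: Cp2Zr(H)Cl (2 equiv), THF, 50 °C; then I2, 0 °C
Reagents that add atoms: iodine, II
Why: hydrozirconation adds Zr–H syn, and with excess hydride at 50 °C zirconium should settle on the less hindered, methyl-bearing carbon; iodinolysis with retention gives the (E)-2-iodoalkene, and the trisubstituted alkenes do not react.

Step 12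
Reactants: 11 tert-butyl{[(1S,3R)-3-(2-iodoethyl)-2,2-dimethyl-4-methylidenecyclohexyl]oxy}dimethylsilane; 19 (2E,6E,10E)-2-iodo-7,11,15-trimethylhexadeca-2,6,10,14-tetraene
Product: 21 tert-butyl{[(1S,3R)-2,2-dimethyl-4-methylidene-3-[(3E,7E,11E)-3,8,12,16-tetramethylheptadeca-3,7,11,15-tetraen-1-yl]cyclohexyl]oxy}dimethylsilane, via alkylzinc iodide 20 (not isolated)
Conditions: Zn dust, LiCl, THF, 40 °C; then 19, Pd(dppf)Cl2 (5 mol %), THF, 50 °C
Reagents that add atoms: none
Why: zinc insertion into the primary iodide and Negishi sp3–sp2 coupling with the alkenyl iodide proceed with retention of the alkene geometry; the silyl ether, the exocyclic methylene and the trisubstituted alkenes are inert.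

Step 13
Reactants: 21 tert-butyl{[(1S,3R)-2,2-dimethyl-4-methylidene-3-[(3E,7E,11E)-3,8,12,16-tetramethylheptadeca-3,7,11,15-tetraen-1-yl]cyclohexyl]oxy}dimethylsilane
Product: 22 achilleol A, (1S,3R)-2,2-dimethyl-4-methylidene-3-[(3E,7E,11E)-3,8,12,16-tetramethylheptadeca-3,7,11,15-tetraen-1-yl]cyclohexan-1-ol
Conditions: TBAF, THF, 50 °C
Reagents that add atoms: none
Why: fluoride cleaves the hindered silyl ether under conditions that touch neither the stereocentres nor the alkenes.

**Compound list**

1 | 4,4-dimethylcyclohex-2-en-1-one | CC1(C)CCC(=O)C=C1 | starting material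
2 | 4,4-dimethylcyclohexa-2,5-dien-1-one | CC1(C)C=CC(=O)C=C1 | intermediate
3 | rac-5,5-dimethyl-7-oxabicyclo[4.1.0]hept-3-en-2-one | CC1(C)C=CC(=O)C2OC12 | intermediate
4 | 4,4-dimethylcyclohex-5-ene-1,3-dione (enol form: 3-hydroxy-4,4-dimethylcyclohexa-2,5-dien-1-one) | CC1(C)C=CC(=O)CC1=O | intermediate
5 | 2,3-dibromoprop-1-ene | C=C(Br)CBr | starting material
6 | 2-(2-bromoprop-2-en-1-yl)-4,4-dimethylcyclohex-5-ene-1,3-dione (racemising) | C=C(Br)CC1C(=O)C=CC(C)(C)C1=O | intermediate
7 | (1R,4R)-3,3-dimethyl-8-methylidenebicyclo[2.2.2]octane-2,6-dione | C=C1C[C@H]2C(=O)C(C)(C)[C@@H]1CC2=O | intermediate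
8 | methyl 2-[(1R)-2,2-dimethyl-6-methylidene-3-oxocyclohexyl]acetate | C=C1CCC(=O)C(C)(C)[C@@H]1CC(=O)OC | intermediate
9 | (1S,3R)-3-(2-hydroxyethyl)-2,2-dimethyl-4-methylidenecyclohexan-1-ol | C=C1CC[C@H](O)C(C)(C)[C@@H]1CCO | intermediate
10 | (1S,3R)-3-(2-iodoethyl)-2,2-dimethyl-4-methylidenecyclohexan-1-ol | C=C1CC[C@H](O)C(C)(C)[C@@H]1CCI | intermediate
11 | tert-butyl{[(1S,3R)-3-(2-iodoethyl)-2,2-dimethyl-4-methylidenecyclohexyl]oxy}dimethylsilane | C=C1CC[C@H](O[Si](C)(C)C(C)(C)C)C(C)(C)[C@@H]1CCI | intermediate
12 | (2E,6E)-1-bromo-3,7,11-trimethyldodeca-2,6,10-triene ((2E,6E)-farnesyl bromide) | BrC/C=C(\C)CC/C=C(\C)CCC=C(C)C | starting material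
13 | trimethyl(prop-1-yn-1-yl)silane | CC#C[Si](C)(C)C | starting material
14 | [3-(trimethylsilyl)prop-2-yn-1-yl]lithium | [Li]CC#C[Si](C)(C)C | intermediate
15 | trimethyl[(5E,9E)-6,10,14-trimethylpentadeca-5,9,13-trien-1-yn-1-yl]silane | C[Si](C)(C)C#CCC/C=C(\C)CC/C=C(\C)CCC=C(C)C | intermediate
16 | [(5E,9E)-6,10,14-trimethylpentadeca-5,9,13-trien-1-yn-1-yl]lithium | [Li]C#CCC/C=C(\C)CC/C=C(\C)CCC=C(C)C | intermediate
17 | (6E,10E)-7,11,15-trimethylhexadeca-6,10,14-trien-2-yne | CC#CCC/C=C(\C)CC/C=C(\C)CCC=C(C)C | intermediate
18 | chloridobis(cyclopentadienyl)[(2E,6E,10E)-7,11,15-trimethylhexadeca-2,6,10,14-tetraen-2-yl]zirconium | C/C(=C\CC/C=C(\C)CC/C=C(\C)CCC=C(C)C)[Zr](Cl)(C1C=CC=C1)C1C=CC=C1 | intermediate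
19 | (2E,6E,10E)-2-iodo-7,11,15-trimethylhexadeca-2,6,10,14-tetraene | C/C(I)=C\CC/C=C(\C)CC/C=C(\C)CCC=C(C)C | intermediate
20 | {2-[(1R,3S)-3-(tert-butyldimethylsilyloxy)-2,2-dimethyl-6-methylidenecyclohexyl]ethyl}zinc iodide | C=C1CC[C@H](O[Si](C)(C)C(C)(C)C)C(C)(C)[C@@H]1CC[Zn]I | intermediate
21 | tert-butyl{[(1S,3R)-2,2-dimethyl-4-methylidene-3-[(3E,7E,11E)-3,8,12,16-tetramethylheptadeca-3,7,11,15-tetraen-1-yl]cyclohexyl]oxy}dimethylsilane | C=C1CC[C@H](O[Si](C)(C)C(C)(C)C)C(C)(C)[C@@H]1CC/C(C)=C/CC/C=C(\C)CC/C=C(\C)CCC=C(C)C | intermediate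
22 | achilleol A, (1S,3R)-2,2-dimethyl-4-methylidene-3-[(3E,7E,11E)-3,8,12,16-tetramethylheptadeca-3,7,11,15-tetraen-1-yl]cyclohexan-1-ol | C=C1CC[C@H](O)C(C)(C)[C@@H]1CC/C(C)=C/CC/C=C(\C)CC/C=C(\C)CCC=C(C)C | target

**Step count and risks**

Total step count: 13. Longest linear sequence: 10 steps (steps 1 to 8, 12 and 13).

Steps most likely to fail:

1. Step 4 (Proposed new method). The alkenylpalladium may be trapped by the enol oxygen (O-vinylation towards a furan) or reduced by formate before it can insert, the dione may be allylated twice, and the catalyst may discriminate poorly between the two equilibrating enantiomers of the intermediate. Fallback (sets out from 4 and 5, comes back at 8): 6 is made on purpose and isolated by Tsuji–Trost C-allylation (Pd(PPh3)4, Et3N, THF, rt). Its ring is closed away from any metal–enol contact by a tin hydride mediated 6-exo vinyl radical cyclisation onto the enone (Bu3SnH, AIBN, benzene, 80 °C, slow addition), which should give rac-3,3-dimethyl-8-methylidenebicyclo[2.2.2]octane-2,6-dione F1. Aqueous NaOH opens F1 by the same retro-Claisen cleavage to rac-2-(2,2-dimethyl-6-methylidene-3-oxocyclohexyl)acetic acid F2. Classical resolution of F2 through its crystalline salt with one enantiomer of 1-phenylethylamine (antipode chosen by a crystallisation screen) gives 2-[(1R)-2,2-dimethyl-6-methylidene-3-oxocyclohexyl]acetic acid F3, and TMSCHN2 in toluene/MeOH returns 8. This costs at least half of the material but uses only known reaction types.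

2. Step 11. Zirconium may add to both alkyne carbons, which would give regioisomeric alkenyl iodides that are hard to separate and would carry a misplaced double bond into the target. Fallback (sets out from 12 and from alkylzinc iodide 20, made from 11 as in step 12; comes back at 21): 12 is alkylated with lithiated acetaldehyde N-cyclohexylimine (LDA, THF, −78 °C) and hydrolysed with aqueous oxalic acid to (4E,8E)-5,9,13-trimethyltetradeca-4,8,12-trienal F4. CBr4 and PPh3 (first stage of the Corey–Fuchs sequence) convert it into (5E,9E)-1,1-dibromo-6,10,14-trimethylpentadeca-1,5,9,13-tetraene F5. A Negishi coupling of F5 with 20 (Pd(DPEphos)Cl2, THF) should take place only at the bromine trans to the chain and give {[(1S,3R)-3-[(3Z,7E,11E)-3-bromo-8,12,16-trimethylheptadeca-3,7,11,15-tetraen-1-yl]-2,2-dimethyl-4-methylidenecyclohexyl]oxy}(tert-butyl)dimethylsilane F6. A second Negishi coupling with MeZnCl (Pd(t-Bu3P)2, THF) replaces the remaining bromine with retention and gives 21. The 3′E geometry then follows from the order of the two couplings and not from a regioselective hydrometalation.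

3. Step 6. Hydride delivery to the ring ketone may show poor facial selectivity, because the ring with two sp2 carbons is flexible and the gem-dimethyl group shields both faces alike. Fallback (sets out from 8, comes back at 9): the ketone alone is reduced under reagent control with (R)-2-methyl-CBS-oxazaborolidine (cat.) and BH3·SMe2 in THF (large group: the quaternary carbon), which should give methyl 2-[(1R,3S)-3-hydroxy-2,2-dimethyl-6-methylidenecyclohexyl]acetate F7. DBU (cat.) in warm toluene closes only the cis isomer to the bridged lactone (1S,5R)-9,9-dimethyl-6-methylidene-2-oxabicyclo[3.3.1]nonan-3-one F8, which separates it from any trans hydroxy ester, and LiAlH4 opens F8 to 9.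

**Further compounds**

F1 | step 4 | rac-3,3-dimethyl-8-methylidenebicyclo[2.2.2]octane-2,6-dione | C=C1CC2C(=O)C(C)(C)C1CC2=O
F2 | step 4 | rac-2-(2,2-dimethyl-6-methylidene-3-oxocyclohexyl)acetic acid | C=C1CCC(=O)C(C)(C)C1CC(=O)O
F3 | step 4 | 2-[(1R)-2,2-dimethyl-6-methylidene-3-oxocyclohexyl]acetic acid | C=C1CCC(=O)C(C)(C)[C@@H]1CC(=O)O
F4 | step 11 | (4E,8E)-5,9,13-trimethyltetradeca-4,8,12-trienal | O=CCC/C=C(\C)CC/C=C(\C)CCC=C(C)C
F5 | step 11 | (5E,9E)-1,1-dibromo-6,10,14-trimethylpentadeca-1,5,9,13-tetraene | BrC(Br)=CCC/C=C(\C)CC/C=C(\C)CCC=C(C)C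
F6 | step 11 | {[(1S,3R)-3-[(3Z,7E,11E)-3-bromo-8,12,16-trimethylheptadeca-3,7,11,15-tetraen-1-yl]-2,2-dimethyl-4-methylidenecyclohexyl]oxy}(tert-butyl)dimethylsilane | C=C1CC[C@H](O[Si](C)(C)C(C)(C)C)C(C)(C)[C@@H]1CC/C(Br)=C/CC/C=C(\C)CC/C=C(\C)CCC=C(C)C
F7 | step 6 | methyl 2-[(1R,3S)-3-hydroxy-2,2-dimethyl-6-methylidenecyclohexyl]acetate | C=C1CC[C@H](O)C(C)(C)[C@@H]1CC(=O)OC
F8 | step 6 | (1S,5R)-9,9-dimethyl-6-methylidene-2-oxabicyclo[3.3.1]nonan-3-one | C=C1CC[C@H](O2)C(C)(C)[C@@H]1CC2=O
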